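**Retrosynthetic overview**
1. Target 21 comes from 20 by one double oxidation (ArCH2OH to ArCHO, allylic CHOH to enone); 20 comes from triol 18 by lipase-catalysed regioselective palmitoylation of the C7 hydroxymethyl.
2. 18 comes from chromano-phthalide 17 by LiAlH4 opening of the lactone that carried C7-CH2O and C8-C=O in differentiated form; 17 comes from aldehyde 15 plus isobutenyl Grignard 16; 15 comes from 2-vinylchroman 12 by hydroboration and oxidation.
3. 12 comes from phenol allyl carbonate 11 by Pd-catalysed asymmetric allylic O-alkylation, which closes the dihydropyran ring and sets the only stereocentre.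
4. 11 comes from bromophenol-phthalide 4 and the C6 dienyl unit 7 (hydroboration, B-alkyl Suzuki); 4 comes from the symmetric benzyl alcohol 1 (iodination, carbonylative lactonisation, peri-selective O-demethylation).
5. Ring order: benzene ring bought; γ-lactone (phthalide) ring first (step 2); dihydropyran ring second (step 9); the lactone is opened again in step 13.

Assumption: the (R,R)-Trost ligand is taken to give the (S)-chroman from the (Z)-carbonate (E and Z carbonates give opposite enantiomers), assigned by analogy and not from a confirmed precedent; the first batch of 12 is checked by chiral HPLC/VCD and the (S,S)-ligand is used if the sense is reversed.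

**Route**

Step 1
Reactants: 1 (4-bromo-3,5-dimethoxyphenyl)methanol
Product: 2 (4-bromo-2-iodo-3,5-dimethoxyphenyl)methanol
Conditions: NIS (1.05 eq), TFA (0.2 eq), MeCN, 0 °C to rt
Reagents that add atoms: N-iodosuccinimide, O=C1CCC(=O)N1I
Why: Electrophilic aromatic iodination can only occur at the two equivalent free positions, each ortho to one OMe and para to the other, so a single mono-iodide forms.

Step 2
Reactants: 2 (4-bromo-2-iodo-3,5-dimethoxyphenyl)methanol
Product: 3 6-bromo-5,7-dimethoxyisobenzofuran-1(3H)-one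
Conditions: PdCl2(PPh3)2 (5 mol%), CO (1 atm), Et3N (2 eq), DMF, 70 °C
Reagents that add atoms: carbon monoxide, [C-]#[O+]
Why: Pd-catalysed carbonylative lactonisation: Pd(0) inserts into C–I far faster than into the C–Br bond flanked by two OMe groups, CO inserts, and the neighbouring benzylic OH captures the acyl-Pd to close the γ-lactone.

Step 3
Reactants: 3 6-bromo-5,7-dimethoxyisobenzofuran-1(3H)-one
Product: 4 6-bromo-7-hydroxy-5-methoxyisobenzofuran-1(3H)-one
Conditions: BCl3 (1.5 eq), CH2Cl2, −78 to 0 °C; then H2O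
Reagents that add atoms: none
Why: Chelation-controlled Lewis-acid O-demethylation: BCl3 binds the lactone carbonyl and the peri 7-OMe in a six-membered chelate, so only that methyl is removed and the 5-OMe, lactone and aryl bromide are untouched.

Step 4
Reactants: 5 (Z)-3-methylpent-2-en-4-yn-1-ol
Product: 6 (Z)-tert-butyldimethyl[(3-methylpent-2-en-4-yn-1-yl)oxy]silane
Conditions: TBSCl (1.1 eq), imidazole (1.5 eq), CH2Cl2, 0 °C to rt
Reagents that add atoms: tert-butyldimethylsilyl chloride, CC(C)(C)[Si](C)(C)Cl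
Why: Silyl ether formation masks the OH for the later hydroboration and Suzuki steps and makes the C6 unit non-volatile.

Step 5
Reactants: 6 (Z)-tert-butyldimethyl[(3-methylpent-2-en-4-yn-1-yl)oxy]silane
Product: 7 (Z)-tert-butyldimethyl[(3-methylpenta-2,4-dien-1-yl)oxy]silane
Conditions: H2 (1 atm), Lindlar catalyst, quinoline, hexane, 0 °C to rt, stopped after 1 eq H2
Reagents that add atoms: none
Why: Lindlar semi-hydrogenation stops at the alkene on the poisoned catalyst, turning the terminal alkyne into a vinyl group while the trisubstituted (Z)-alkene keeps its geometry.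

Step 6
Reactants: 7 (Z)-tert-butyldimethyl[(3-methylpenta-2,4-dien-1-yl)oxy]silane; 4 6-bromo-7-hydroxy-5-methoxyisobenzofuran-1(3H)-one
Product: 9 6-[(Z)-5-(tert-butyldimethylsilyloxy)-3-methylpent-3-en-1-yl]-7-hydroxy-5-methoxyisobenzofuran-1(3H)-one, via alkyl-9-BBN borane 8 (not isolated)
Conditions: 7 (1.3 eq), 9-BBN (1.35 eq), THF, 0 °C to rt; then 4, SPhos Pd G2 (5 mol%), aq. K3PO4 (4 eq), THF/DMF, 60 °C; pH 4 work-up
Reagents that add atoms: 9-borabicyclo[3.3.1]nonane, B1C2CCCC1CCC2 (its boron unit stays only in 8)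
Why: Anti-Markovnikov hydroboration by bulky 9-BBN takes only the monosubstituted vinyl of the diene, and the primary alkylborane then undergoes B-alkyl Suzuki–Miyaura coupling at the hindered aryl bromide with the (Z)-alkene retained.

Step 7
Reactants: 9 6-[(Z)-5-(tert-butyldimethylsilyloxy)-3-methylpent-3-en-1-yl]-7-hydroxy-5-methoxyisobenzofuran-1(3H)-one
Product: 10 7-hydroxy-6-[(Z)-5-hydroxy-3-methylpent-3-en-1-yl]-5-methoxyisobenzofuran-1(3H)-one
Conditions: TBAF (1.2 eq), AcOH (1.2 eq), THF, 0 °C to rt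
Reagents that add atoms: none
Why: Buffered fluoride desilylation frees the primary allylic alcohol without affecting the lactone or the alkene geometry.

Step 8
Reactants: 10 7-hydroxy-6-[(Z)-5-hydroxy-3-methylpent-3-en-1-yl]-5-methoxyisobenzofuran-1(3H)-one
Product: 11 (Z)-5-(7-hydroxy-5-methoxy-1-oxo-1,3-dihydroisobenzofuran-6-yl)-3-methylpent-2-en-1-yl methyl carbonate
Conditions: ClCO2Me (1.1 eq), pyridine (3 eq), CH2Cl2, −20 to 0 °C
Reagents that add atoms: methyl chloroformate, COC(=O)Cl
Why: Chemoselective carbonate formation: the unhindered primary allylic alcohol reacts much faster than the phenol, which is hindered and hydrogen-bonded to the lactone carbonyl.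

Step 9
Reactants: 11 (Z)-5-(7-hydroxy-5-methoxy-1-oxo-1,3-dihydroisobenzofuran-6-yl)-3-methylpent-2-en-1-yl methyl carbonate
Product: 12 (S)-5-methoxy-2-methyl-2-vinyl-3,4-dihydro-2H,7H-furo[3,4-h]chromen-9-one
Conditions: Pd2(dba)3·CHCl3 (2.5 mol%), (R,R)-DACH-phenyl Trost ligand (7.5 mol%), AcOH (1 eq), CH2Cl2 (0.05 M), rt
Reagents that add atoms: none
Why: Intramolecular Trost asymmetric allylic alkylation: decarboxylative ionisation gives a π-allyl-Pd complex, the phenol attacks the more substituted terminus to close the six-membered ring, and the chiral diphosphine selects one of the equilibrating π-allyl faces (AcOH slows cyclisation), setting quaternary C2 as (S).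

Step 10
Reactants: 12 (S)-5-methoxy-2-methyl-2-vinyl-3,4-dihydro-2H,7H-furo[3,4-h]chromen-9-one
Product: 14 (S)-2-(2-hydroxyethyl)-5-methoxy-2-methyl-3,4-dihydro-2H,7H-furo[3,4-h]chromen-9-one, via alkyl-9-BBN borane 13 (not isolated)
Conditions: 9-BBN (1.5 eq), THF, 0 °C to rt; then NaBO3·4H2O (5 eq), H2O, rt
Reagents that add atoms: 9-borabicyclo[3.3.1]nonane, B1C2CCCC1CCC2 (its boron unit stays only in 13); sodium perborate, [Na+].[O-]OB=O
Why: Hydroboration–oxidation: 9-BBN adds anti-Markovnikov to the vinyl group and does not reduce the lactone, and mild perborate oxidation gives the primary alcohol without touching the stereocentre.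

Step 11
Reactants: 14 (S)-2-(2-hydroxyethyl)-5-methoxy-2-methyl-3,4-dihydro-2H,7H-furo[3,4-h]chromen-9-one
Product: 15 (S)-2-(5-methoxy-2-methyl-9-oxo-3,4,7,9-tetrahydro-2H-furo[3,4-h]chromen-2-yl)acetaldehyde
Conditions: Dess–Martin periodinane (1.3 eq), CH2Cl2, 0 °C to rt; used directly
Reagents that add atoms: none
Why: Dess–Martin oxidation gives the β-aryloxy aldehyde under non-basic conditions, avoiding the β-elimination (retro-oxa-Michael) that would open the chroman and endanger C2.

Step 12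
Reactants: 15 (S)-2-(5-methoxy-2-methyl-9-oxo-3,4,7,9-tetrahydro-2H-furo[3,4-h]chromen-2-yl)acetaldehyde; 16 2-methyl-1-propenylmagnesium bromide
Product: 17 (2S)-2-(2-hydroxy-4-methylpent-3-en-1-yl)-5-methoxy-2-methyl-3,4-dihydro-2H,7H-furo[3,4-h]chromen-9-one (both carbinol epimers)
Conditions: 16 (1.3 eq, 0.5 M in THF), THF, −78 °C; pH 7 buffer quench at −78 °C
Reagents that add atoms: none
Why: Grignard 1,2-addition at −78 °C is chemoselective for the aldehyde over the electron-rich aryl lactone; the new carbinol centre is an irrelevant epimer mixture because it is oxidised in step 15.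

Step 13
Reactants: 17 (2S)-2-(2-hydroxy-4-methylpent-3-en-1-yl)-5-methoxy-2-methyl-3,4-dihydro-2H,7H-furo[3,4-h]chromen-9-one
Product: 18 1-[(2S)-7,8-bis(hydroxymethyl)-5-methoxy-2-methylchroman-2-yl]-4-methylpent-3-en-2-ol
Conditions: LiAlH4 (2 eq), THF, 0 °C; Fieser work-up (H2O, 15% NaOH, H2O), no acid
Reagents that add atoms: none
Why: Hydride reduction of the lactone opens the phthalide to the two benzylic alcohols while the allylic alcohol, alkene and tertiary aryl ether are inert.

Step 14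
Reactants: 18 1-[(2S)-7,8-bis(hydroxymethyl)-5-methoxy-2-methylchroman-2-yl]-4-methylpent-3-en-2-ol; 19 vinyl palmitate
Product: 20 [(2S)-8-(hydroxymethyl)-2-(2-hydroxy-4-methylpent-3-en-1-yl)-5-methoxy-2-methylchroman-7-yl]methyl hexadecanoate
Conditions: immobilised Candida antarctica lipase B (a lipase, Novozym 435), 19 (1.5 eq), MTBE, 4 Å MS, 30 °C; HPLC control, enzyme filtered off
Reagents that add atoms: none
Why: Lipase-catalysed irreversible transesterification (acyl-enzyme from the vinyl ester): the enzyme acylates only the unhindered primary benzylic alcohol at C7, because the C8 hydroxymethyl is flanked by two ortho substituents and the secondary alcohol carries two large groups that do not fit the alcohol pocket.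

Step 15
Reactants: 20 [(2S)-8-(hydroxymethyl)-2-(2-hydroxy-4-methylpent-3-en-1-yl)-5-methoxy-2-methylchroman-7-yl]methyl hexadecanoate
Product: 21 [(2S)-8-formyl-5-methoxy-2-methyl-2-(4-methyl-2-oxopent-3-en-1-yl)chroman-7-yl]methyl hexadecanoate
Conditions: Dess–Martin periodinane (3 eq), CH2Cl2, 0 °C to rt; Na2S2O3/NaHCO3 wash, no base afterwards
Reagents that add atoms: none
Why: Double Dess–Martin oxidation converts the benzylic alcohol into the aryl aldehyde and the allylic alcohol into the enone in one neutral operation, so the base-sensitive β-aryloxy ketone (C2 stereocentre) and the palmitate survive.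

**Compound list**
1 | (4-bromo-3,5-dimethoxyphenyl)methanol | COc1cc(CO)cc(OC)c1Br | starting material
2 | (4-bromo-2-iodo-3,5-dimethoxyphenyl)methanol | COc1cc(CO)c(I)c(OC)c1Br | intermediate
3 | 6-bromo-5,7-dimethoxyisobenzofuran-1(3H)-one | O=C1OCc2cc(OC)c(Br)c(OC)c12 | intermediate
4 | 6-bromo-7-hydroxy-5-methoxyisobenzofuran-1(3H)-one | O=C1OCc2cc(OC)c(Br)c(O)c12 | intermediate
5 | (Z)-3-methylpent-2-en-4-yn-1-ol | C#C/C(C)=C\CO | starting material
6 | (Z)-tert-butyldimethyl[(3-methylpent-2-en-4-yn-1-yl)oxy]silane | C#C/C(C)=C\CO[Si](C)(C)C(C)(C)C | intermediate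
7 | (Z)-tert-butyldimethyl[(3-methylpenta-2,4-dien-1-yl)oxy]silane | C=C/C(C)=C\CO[Si](C)(C)C(C)(C)C | intermediate
8 | 9-[(Z)-5-(tert-butyldimethylsilyloxy)-3-methylpent-3-en-1-yl]-9-borabicyclo[3.3.1]nonane | CC(C)(C)[Si](C)(C)OC/C=C(/C)CCB1C2CCCC1CCC2 | intermediate
9 | 6-[(Z)-5-(tert-butyldimethylsilyloxy)-3-methylpent-3-en-1-yl]-7-hydroxy-5-methoxyisobenzofuran-1(3H)-one | O=C1OCc2cc(OC)c(CC/C(C)=C\CO[Si](C)(C)C(C)(C)C)c(O)c12 | intermediate
10 | 7-hydroxy-6-[(Z)-5-hydroxy-3-methylpent-3-en-1-yl]-5-methoxyisobenzofuran-1(3H)-one | O=C1OCc2cc(OC)c(CC/C(C)=C\CO)c(O)c12 | intermediate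
11 | (Z)-5-(7-hydroxy-5-methoxy-1-oxo-1,3-dihydroisobenzofuran-6-yl)-3-methylpent-2-en-1-yl methyl carbonate | O=C1OCc2cc(OC)c(CC/C(C)=C\COC(=O)OC)c(O)c12 | intermediate
12 | (S)-5-methoxy-2-methyl-2-vinyl-3,4-dihydro-2H,7H-furo[3,4-h]chromen-9-one (chroman fused at C7/C8 to a γ-lactone, lactone CH2 on chroman C7, lactone C=O on chroman C8) | O=C1OCc3cc(OC)c2c(c13)O[C@](C)(C=C)CC2 | intermediate
13 | (R)-2-[2-(9-borabicyclo[3.3.1]nonan-9-yl)ethyl]-5-methoxy-2-methyl-3,4-dihydro-2H,7H-furo[3,4-h]chromen-9-one | O=C1OCc3cc(OC)c2c(c13)O[C@](C)(CCB4C5CCCC4CCC5)CC2 | intermediate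
14 | (S)-2-(2-hydroxyethyl)-5-methoxy-2-methyl-3,4-dihydro-2H,7H-furo[3,4-h]chromen-9-one | O=C1OCc3cc(OC)c2c(c13)O[C@](C)(CCO)CC2 | intermediate
15 | (S)-2-(5-methoxy-2-methyl-9-oxo-3,4,7,9-tetrahydro-2H-furo[3,4-h]chromen-2-yl)acetaldehyde | O=C1OCc3cc(OC)c2c(c13)O[C@](C)(CC=O)CC2 | intermediate
16 | 2-methyl-1-propenylmagnesium bromide | CC(C)=C[Mg]Br | starting material
17 | (2S)-2-(2-hydroxy-4-methylpent-3-en-1-yl)-5-methoxy-2-methyl-3,4-dihydro-2H,7H-furo[3,4-h]chromen-9-one (carbinol epimers) | O=C1OCc3cc(OC)c2c(c13)O[C@](C)(CC(O)C=C(C)C)CC2 | intermediate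
18 | 1-[(2S)-7,8-bis(hydroxymethyl)-5-methoxy-2-methylchroman-2-yl]-4-methylpent-3-en-2-ol (carbinol epimers) | OCc1cc(OC)c2c(c1CO)O[C@](C)(CC(O)C=C(C)C)CC2 | intermediate
19 | vinyl palmitate (vinyl hexadecanoate) | CCCCCCCCCCCCCCCC(=O)OC=C | starting material
20 | [(2S)-8-(hydroxymethyl)-2-(2-hydroxy-4-methylpent-3-en-1-yl)-5-methoxy-2-methylchroman-7-yl]methyl hexadecanoate (carbinol epimers) | CCCCCCCCCCCCCCCC(=O)OCc1cc(OC)c2c(c1CO)O[C@](C)(CC(O)C=C(C)C)CC2 | intermediate
21 | [(2S)-8-formyl-5-methoxy-2-methyl-2-(4-methyl-2-oxopent-3-en-1-yl)chroman-7-yl]methyl hexadecanoate | CCCCCCCCCCCCCCCC(=O)OCc1cc(OC)c2c(c1C=O)O[C@](C)(CC(=O)C=C(C)C)CC2 | target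

**Totals**
Total step count: 15 (steps 4 and 5 are the side branch).
Longest linear sequence: 13 steps (1 to 21 through steps 1–3 and 6–15).

**Three steps most likely to fail**

Step 6 is the first risk: oxidative addition at the hindered, phenoxide-bearing aryl bromide may be slow and the alkyl-Pd may lose β-hydride. The fallback reverses the polarity of the sp3–sp2 coupling; it sets out from 4 and comes back at 9. Compound 4 is vinylated with potassium vinyltrifluoroborate (PdCl2(dppf), Et3N, n-PrOH, 90 °C) to 7-hydroxy-5-methoxy-6-vinylisobenzofuran-1(3H)-one F1. Separately, but-2-yn-1-ol is treated with Red-Al and then I2 to give (Z)-3-iodobut-2-en-1-ol F2, which is silylated (TBSCl, imidazole) to (Z)-tert-butyl[(3-iodobut-2-en-1-yl)oxy]dimethylsilane F3. F1 is hydroborated at the styrene terminus with 9-BBN (2.2 eq) to 7-hydroxy-5-methoxy-6-[2-(9-borabicyclo[3.3.1]nonan-9-yl)ethyl]isobenzofuran-1(3H)-one F4, which is coupled in the same flask with the unhindered vinyl iodide F3 (PdCl2(dppf), aq. K3PO4, THF/DMF, rt) to give 9.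

Step 9 is the second risk: the ee and sense of induction are untested for this lactone-bonded phenol, and Pd(0) could re-ionise the product. The fallback sets the centre by Sharpless epoxidation instead; it sets out from 10 and comes back at 12. Epoxidation of 10 (Ti(OiPr)4, L-(+)-diethyl tartrate, TBHP, 4 Å MS, CH2Cl2, −20 °C) gives 7-hydroxy-6-{2-[(2R,3S)-3-(hydroxymethyl)-2-methyloxiran-2-yl]ethyl}-5-methoxyisobenzofuran-1(3H)-one F5. Catalytic CSA in CH2Cl2 at 0 °C lets the phenol open the epoxide 6-exo at the tertiary carbon with inversion to give (S)-2-[(S)-1,2-dihydroxyethyl]-5-methoxy-2-methyl-3,4-dihydro-2H,7H-furo[3,4-h]chromen-9-one F6. NaIO4 (THF/H2O) cleaves the diol to (S)-5-methoxy-2-methyl-9-oxo-3,4,7,9-tetrahydro-2H-furo[3,4-h]chromene-2-carbaldehyde F7, and Wittig methylenation (Ph3P=CH2, THF, −78 to 0 °C) gives 12.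

Step 14 is the third risk: the lipase may not discriminate cleanly between the two benzylic hydroxymethyl groups, and the mono-ester can undergo acyl migration. The fallback uses the lactone itself to differentiate C7 from C8; it sets out from 17 and comes back at 21. Lactone 17 is opened with MeNH(OMe)·HCl/Me2AlCl (CH2Cl2, 0 °C) to (2S)-7-(hydroxymethyl)-2-(2-hydroxy-4-methylpent-3-en-1-yl)-N,5-dimethoxy-N,2-dimethylchromane-8-carboxamide F8. Its primary benzylic OH is acylated with palmitoyl chloride (1.05 eq, pyridine, CH2Cl2, −20 °C) to {(2S)-2-(2-hydroxy-4-methylpent-3-en-1-yl)-5-methoxy-8-[methoxy(methyl)carbamoyl]-2-methylchroman-7-yl}methyl hexadecanoate F9. Cp2Zr(H)Cl (THF, rt) reduces the Weinreb amide to the aldehyde without touching the ester, giving [(2S)-8-formyl-2-(2-hydroxy-4-methylpent-3-en-1-yl)-5-methoxy-2-methylchroman-7-yl]methyl hexadecanoate F10, and Dess–Martin oxidation of the remaining allylic alcohol gives 21.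

**Further compounds**
F1 | step 6 | 7-hydroxy-5-methoxy-6-vinylisobenzofuran-1(3H)-one | O=C1OCc2cc(OC)c(C=C)c(O)c12
F2 | step 6 | (Z)-3-iodobut-2-en-1-ol | C/C(I)=C/CO
F3 | step 6 | (Z)-tert-butyl[(3-iodobut-2-en-1-yl)oxy]dimethylsilane | C/C(I)=C/CO[Si](C)(C)C(C)(C)C
F4 | step 6 | 7-hydroxy-5-methoxy-6-[2-(9-borabicyclo[3.3.1]nonan-9-yl)ethyl]isobenzofuran-1(3H)-one | O=C1OCc2cc(OC)c(CCB3C4CCCC3CCC4)c(O)c12
F5 | step 9 | 7-hydroxy-6-{2-[(2R,3S)-3-(hydroxymethyl)-2-methyloxiran-2-yl]ethyl}-5-methoxyisobenzofuran-1(3H)-one | OC[C@@H]1O[C@]1(C)CCc1c(OC)cc2COC(=O)c2c1O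
F6 | step 9 | (S)-2-[(S)-1,2-dihydroxyethyl]-5-methoxy-2-methyl-3,4-dihydro-2H,7H-furo[3,4-h]chromen-9-one | O=C1OCc3cc(OC)c2c(c13)O[C@](C)([C@@H](O)CO)CC2
F7 | step 9 | (S)-5-methoxy-2-methyl-9-oxo-3,4,7,9-tetrahydro-2H-furo[3,4-h]chromene-2-carbaldehyde | O=C1OCc3cc(OC)c2c(c13)O[C@](C)(C=O)CC2
F8 | step 14 | (2S)-7-(hydroxymethyl)-2-(2-hydroxy-4-methylpent-3-en-1-yl)-N,5-dimethoxy-N,2-dimethylchromane-8-carboxamide | CON(C)C(=O)c1c(CO)cc(OC)c2c1O[C@](C)(CC(O)C=C(C)C)CC2
F9 | step 14 | {(2S)-2-(2-hydroxy-4-methylpent-3-en-1-yl)-5-methoxy-8-[methoxy(methyl)carbamoyl]-2-methylchroman-7-yl}methyl hexadecanoate | CON(C)C(=O)c1c(COC(=O)CCCCCCCCCCCCCCC)cc(OC)c2c1O[C@](C)(CC(O)C=C(C)C)CC2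
F10 | step 14 | [(2S)-8-formyl-2-(2-hydroxy-4-methylpent-3-en-1-yl)-5-methoxy-2-methylchroman-7-yl]methyl hexadecanoate | CCCCCCCCCCCCCCCC(=O)OCc1cc(OC)c2c(c1C=O)O[C@](C)(CC(O)C=C(C)C)CC2
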